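**Retrosynthetic overview**
- The free acid is unmasked last from an Evans N-acyl oxazolidinone; hydroperoxide spares the hindered methyl enoate.
- The (Z)-trisubstituted enoate comes from a Still–Gennari olefination of a γ-formyl imide with an α-homoprenyl bis(trifluoroethyl) phosphonoacetate.
- The aldehyde comes from anti-Markovnikov hydration of a terminal alkyne installed by Evans propargylation, which sets the only stereocenter (R).
- The 3-furylpropyl arm comes from hydroboration of the N-pent-4-enoyl imide and B-alkyl Suzuki coupling with 3-bromofuran.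
- No ring is formed: the furan and the oxazolidinone are bought intact.

Assumption: all six building blocks are purchased, and the alkylated phosphonate is used as the racemate because its stereocenter is destroyed in the olefination.

**Route**

Step 1
Reactants: 1 (S)-4-benzyloxazolidin-2-one; 2 pent-4-enoyl chloride
Product: 4 (S)-4-benzyl-3-(pent-4-enoyl)oxazolidin-2-one, via lithium oxazolidinide 3 (not isolated)
Conditions: n-BuLi, THF, −78 °C; then 2, −78 → 0 °C
Reagents that add atoms: none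
Why: N-acylation of the lithiated oxazolidinone by an acid chloride (nucleophilic acyl substitution) is fast and clean at low temperature, and no stereocenter is formed.

Step 2
Reactants: 4 (S)-4-benzyl-3-(pent-4-enoyl)oxazolidin-2-one; 5 3-bromofuran
Product: 7 (S)-4-benzyl-3-[5-(furan-3-yl)pentanoyl]oxazolidin-2-one, via B-alkyl-9-BBN adduct 6 (not isolated)
Conditions: 9-BBN, THF, 0 °C → rt; then 5, PdCl2(dppf) (5 mol%), AsPh3, Cs2CO3, DMF/H2O, rt
Reagents that add atoms: none
Why: 9-BBN hydroborates the terminal alkene anti-Markovnikov without reducing the imide, and the primary alkylborane then undergoes B-alkyl Suzuki–Miyaura coupling with the heteroaryl bromide under room-temperature carbonate conditions that are expected to spare the imide.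

Step 3
Reactants: 7 (S)-4-benzyl-3-[5-(furan-3-yl)pentanoyl]oxazolidin-2-one; 8 propargyl bromide
Product: 10 (S)-4-benzyl-3-[(R)-2-(3-(furan-3-yl)propyl)pent-4-ynoyl]oxazolidin-2-one, via sodium Z-enolate 9 (not isolated)
Conditions: NaN(SiMe3)2, THF, −78 °C; then 8 (3 equiv), −78 → −45 °C
Reagents that add atoms: none
Why: In this Evans asymmetric alkylation the chelated sodium (Z)-enolate is attacked by the activated propargylic bromide on the face opposite the C4 benzyl group, which sets the (R) α-stereocenter with the usual ≥95:5 selectivity.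

Step 4
Reactants: 10 (S)-4-benzyl-3-[(R)-2-(3-(furan-3-yl)propyl)pent-4-ynoyl]oxazolidin-2-one
Product: 11 (S)-4-benzyl-3-[(R)-2-(3-(furan-3-yl)propyl)-5-oxopentanoyl]oxazolidin-2-one
Conditions: CpRu(MeCN)3PF6 (5 mol%), 5,5'-bis(trifluoromethyl)-2,2'-bipyridine (5 mol%), NMP/H2O 4:1, 25 °C
Reagents that add atoms: water, O
Why: Ruthenium-catalysed anti-Markovnikov hydration of the terminal alkyne through a vinylidene gives the aldehyde directly under neutral conditions, so the imide, the furan and the α-stereocenter are untouched and no by-product is formed.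

Step 5
Reactants: 12 methyl 2-[bis(2,2,2-trifluoroethoxy)phosphoryl]acetate; 13 5-bromo-2-methylpent-2-ene
Product: 15 methyl 2-[bis(2,2,2-trifluoroethoxy)phosphoryl]-6-methylhept-5-enoate (racemic), via sodium phosphonoacetate carbanion 14 (not isolated)
Conditions: NaH, THF/DMF 4:1, 0 °C; then 13, 50 °C (12 in 1.5-fold excess)
Reagents that add atoms: none
Why: SN2 C-alkylation of the stabilised phosphonoacetate anion by the primary homoallylic bromide, with excess phosphonate used to suppress dialkylation.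

Step 6
Reactants: 11 (S)-4-benzyl-3-[(R)-2-(3-(furan-3-yl)propyl)-5-oxopentanoyl]oxazolidin-2-one; 15 methyl 2-[bis(2,2,2-trifluoroethoxy)phosphoryl]-6-methylhept-5-enoate
Product: 17 (S)-4-benzyl-3-[(2R,5Z)-2-(3-(furan-3-yl)propyl)-6-(methoxycarbonyl)-10-methylundeca-5,9-dienoyl]oxazolidin-2-one, via potassium phosphonate carbanion 16 (not isolated)
Conditions: 15 (1.3 equiv), KN(SiMe3)2 (1.25 equiv), 18-crown-6, THF, −78 °C; then 11, −78 → −40 °C
Reagents that add atoms: none
Why: In this Still–Gennari olefination the electron-poor trifluoroethyl phosphonate with a crown-sequestered potassium counter-ion eliminates from the kinetic oxaphosphetane to give the (Z)-enoate with the ester cis to the new chain, and the pre-formed weakly basic carbanion does not epimerise the imide α-center.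

Step 7
Reactants: 17 (S)-4-benzyl-3-[(2R,5Z)-2-(3-(furan-3-yl)propyl)-6-(methoxycarbonyl)-10-methylundeca-5,9-dienoyl]oxazolidin-2-one
Product: 19 (2R,5Z)-2-[3-(furan-3-yl)propyl]-6-(methoxycarbonyl)-10-methylundeca-5,9-dienoic acid, via lithium peroxycarboxylate 18 (not isolated)
Conditions: LiOH, 30% H2O2, THF/H2O 3:1, 0 °C; Na2SO3 aq; then cold 1 M HCl to pH 3
Reagents that add atoms: hydrogen peroxide, OO
Why: In this Evans auxiliary hydrolysis the hydroperoxide anion attacks the exocyclic imide carbonyl far faster than it saponifies the hindered α-substituted conjugated methyl ester at 0 °C, and the peroxy acid salt is reduced by sulfite before acidification so the furan, both alkenes and the (R) center survive.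

**Compound list**

1 | (S)-4-benzyloxazolidin-2-one | O=C1N[C@@H](Cc2ccccc2)CO1 | starting material
2 | pent-4-enoyl chloride | C=CCCC(=O)Cl | starting material
3 | lithium (S)-4-benzyl-2-oxooxazolidin-3-ide (formed in the flask) | [Li+].O=C1[N-][C@@H](Cc2ccccc2)CO1 | intermediate
4 | (S)-4-benzyl-3-(pent-4-enoyl)oxazolidin-2-one | C=CCCC(=O)N1[C@@H](Cc2ccccc2)COC1=O | intermediate
5 | 3-bromofuran | Brc1ccoc1 | starting material
6 | (S)-4-benzyl-3-[5-(9-borabicyclo[3.3.1]nonan-9-yl)pentanoyl]oxazolidin-2-one (formed in the flask) | O=C(CCCCB1C2CCCC1CCC2)N1[C@@H](Cc2ccccc2)COC1=O | intermediate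
7 | (S)-4-benzyl-3-[5-(furan-3-yl)pentanoyl]oxazolidin-2-one | O=C(CCCCc1ccoc1)N1[C@@H](Cc2ccccc2)COC1=O | intermediate
8 | propargyl bromide (3-bromoprop-1-yne) | C#CCBr | starting material
9 | sodium (Z)-1-[(S)-4-benzyl-2-oxooxazolidin-3-yl]-5-(furan-3-yl)pent-1-en-1-olate (formed in the flask) | [Na+].[O-]/C(=C\CCCc1ccoc1)N1[C@@H](Cc2ccccc2)COC1=O | intermediate
10 | (S)-4-benzyl-3-[(R)-2-(3-(furan-3-yl)propyl)pent-4-ynoyl]oxazolidin-2-one | C#CC[C@@H](CCCc1ccoc1)C(=O)N1[C@@H](Cc2ccccc2)COC1=O | intermediate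
11 | (S)-4-benzyl-3-[(R)-2-(3-(furan-3-yl)propyl)-5-oxopentanoyl]oxazolidin-2-one | O=CCC[C@@H](CCCc1ccoc1)C(=O)N1[C@@H](Cc2ccccc2)COC1=O | intermediate
12 | methyl 2-[bis(2,2,2-trifluoroethoxy)phosphoryl]acetate | COC(=O)CP(=O)(OCC(F)(F)F)OCC(F)(F)F | starting material
13 | 5-bromo-2-methylpent-2-ene | CC(C)=CCCBr | starting material
14 | sodium salt (carbanion) of 12 (formed in the flask) | [Na+].COC(=O)[CH-]P(=O)(OCC(F)(F)F)OCC(F)(F)F | intermediate
15 | methyl 2-[bis(2,2,2-trifluoroethoxy)phosphoryl]-6-methylhept-5-enoate (racemic) | COC(=O)C(CCC=C(C)C)P(=O)(OCC(F)(F)F)OCC(F)(F)F | intermediate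
16 | potassium salt (carbanion) of 15 (formed in the flask) | [K+].COC(=O)[C-](CCC=C(C)C)P(=O)(OCC(F)(F)F)OCC(F)(F)F | intermediate
17 | (S)-4-benzyl-3-[(2R,5Z)-2-(3-(furan-3-yl)propyl)-6-(methoxycarbonyl)-10-methylundeca-5,9-dienoyl]oxazolidin-2-one | COC(=O)/C(=C\CC[C@@H](CCCc1ccoc1)C(=O)N1[C@@H](Cc2ccccc2)COC1=O)CCC=C(C)C | intermediate
18 | lithium (2R,5Z)-2-[3-(furan-3-yl)propyl]-6-(methoxycarbonyl)-10-methylundeca-5,9-dieneperoxoate (formed in the flask) | [Li+].COC(=O)/C(=C\CC[C@@H](CCCc1ccoc1)C(=O)O[O-])CCC=C(C)C | intermediate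
19 | (2R,5Z)-2-[3-(furan-3-yl)propyl]-6-(methoxycarbonyl)-10-methylundeca-5,9-dienoic acid | COC(=O)/C(=C\CC[C@@H](CCCc1ccoc1)C(=O)O)CCC=C(C)C | target

**Step count and risks**

Total step count: 7. Longest linear sequence: 6 steps (steps 1, 2, 3, 4, 6, 7); step 5 is a one-step side branch.

The three steps most likely to fail:

Step 2 (B-alkyl Suzuki coupling beside a base-sensitive imide). The fallback sets out from 3-bromofuran 5 and builds the chain before the auxiliary is attached. Commercial methyl pent-4-enoate is hydroborated with 9-BBN to methyl 5-(9-borabicyclo[3.3.1]nonan-9-yl)pentanoate F1. This is coupled with 5 (PdCl2(dppf), K3PO4, DMF/H2O, 50 °C) to methyl 5-(furan-3-yl)pentanoate F2. Saponification (LiOH, THF/H2O) gives 5-(furan-3-yl)pentanoic acid F3. PivCl/Et3N converts it into 5-(furan-3-yl)pentanoic pivalic anhydride F4, which acylates 1 (LiCl, Et3N, THF) and comes back to the route at 7.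

Step 4 (catalytic anti-Markovnikov hydration; risk of stalling or of methyl ketone). The fallback sets out from 7 and uses an alkene instead of an alkyne. Enolate 9 is alkylated with allyl iodide to (S)-4-benzyl-3-[(R)-2-(3-(furan-3-yl)propyl)pent-4-enoyl]oxazolidin-2-one F5. Hydroboration with 9-BBN gives (S)-4-benzyl-3-[(S)-5-(9-borabicyclo[3.3.1]nonan-9-yl)-2-(3-(furan-3-yl)propyl)pentanoyl]oxazolidin-2-one F6; the spatial arrangement is unchanged and the descriptor changes only because carbon outranks boron. Buffered oxidation (H2O2, pH 7 phosphate, 0 °C) gives (S)-4-benzyl-3-[(R)-2-(3-(furan-3-yl)propyl)-5-hydroxypentanoyl]oxazolidin-2-one F7. This is oxidised at once with Dess–Martin periodinane (NaHCO3, CH2Cl2), before it can lactonise, and comes back to the route at 11.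

Step 6 (Z-selectivity and reactivity of the α-branched Still–Gennari reagent). The fallback sets out from 11 and builds the alkene by stereospecific cross-coupling. Ramirez olefination (CBr4, PPh3, CH2Cl2, 0 °C) gives (S)-4-benzyl-3-[(R)-6,6-dibromo-2-(3-(furan-3-yl)propyl)hex-5-enoyl]oxazolidin-2-one F8. Bromide 13 with Zn dust and LiCl in THF gives (4-methylpent-3-en-1-yl)zinc bromide F9. Trans-selective Negishi monoalkylation of F8 with F9 (PdCl2(DPEphos), THF, 0 °C → rt) replaces only the bromine trans to the chain and gives (S)-4-benzyl-3-[(2R,5Z)-6-bromo-2-(3-(furan-3-yl)propyl)-10-methylundeca-5,9-dienoyl]oxazolidin-2-one F10. Methoxycarbonylation with retention (Pd(OAc)2, dppf, CO 1 atm, MeOH 5 equiv, Et3N, DMF, 50 °C) comes back to the route at 17.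

**Further compounds**

F1 | step 2 | methyl 5-(9-borabicyclo[3.3.1]nonan-9-yl)pentanoate | COC(=O)CCCCB1C2CCCC1CCC2
F2 | step 2 | methyl 5-(furan-3-yl)pentanoate | COC(=O)CCCCc1ccoc1
F3 | step 2 | 5-(furan-3-yl)pentanoic acid | OC(=O)CCCCc1ccoc1
F4 | step 2 | 5-(furan-3-yl)pentanoic pivalic anhydride | CC(C)(C)C(=O)OC(=O)CCCCc1ccoc1
F5 | step 4 | (S)-4-benzyl-3-[(R)-2-(3-(furan-3-yl)propyl)pent-4-enoyl]oxazolidin-2-one | C=CC[C@@H](CCCc1ccoc1)C(=O)N1[C@@H](Cc2ccccc2)COC1=O
F6 | step 4 | (S)-4-benzyl-3-[(S)-5-(9-borabicyclo[3.3.1]nonan-9-yl)-2-(3-(furan-3-yl)propyl)pentanoyl]oxazolidin-2-one | B1(CCC[C@@H](CCCc2ccoc2)C(=O)N2[C@@H](Cc3ccccc3)COC2=O)C2CCCC1CCC2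
F7 | step 4 | (S)-4-benzyl-3-[(R)-2-(3-(furan-3-yl)propyl)-5-hydroxypentanoyl]oxazolidin-2-one | OCCC[C@@H](CCCc1ccoc1)C(=O)N1[C@@H](Cc2ccccc2)COC1=O
F8 | step 6 | (S)-4-benzyl-3-[(R)-6,6-dibromo-2-(3-(furan-3-yl)propyl)hex-5-enoyl]oxazolidin-2-one | BrC(Br)=CCC[C@@H](CCCc1ccoc1)C(=O)N1[C@@H](Cc2ccccc2)COC1=O
F9 | step 6 | (4-methylpent-3-en-1-yl)zinc bromide | CC(C)=CCC[Zn]Br
F10 | step 6 | (S)-4-benzyl-3-[(2R,5Z)-6-bromo-2-(3-(furan-3-yl)propyl)-10-methylundeca-5,9-dienoyl]oxazolidin-2-one | Br/C(=C\CC[C@@H](CCCc1ccoc1)C(=O)N1[C@@H](Cc2ccccc2)COC1=O)CCC=C(C)C
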